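Ring B, the cyclopentene C1–C2=C3–C3a–C7a, is closed last at C1–C2 by 1,5 C–H insertion of an alkylidene carbene. The step exploits that C2=C3(CH3) is a methyl ketone in disguise and that the methyl-bearing methine C1 is the CH2 of an ethyl group: one operation forms ring B, its olefin and the C1 stereocentre. The precursor is a ring A cyclohexene bearing trans acetyl (C3a) and ethyl (C7a) groups. Its vicinal quaternary centres C4/C5 come from a Diels–Alder reaction of a menthyl-acetal butenolide, a temporary lactone masking the C4 acid and the C5 aldehyde; C3a/C7a are set by conjugate addition and enolate ethylation.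

Key step: step 9

Remarks on the chemistry
- Target numbering: (1R,3aR,4R,5S,7aS)-1,3,4,5,7-pentamethyl-5-[(1E,3E)-2-methyl-4-phenylbuta-1,3-dien-1-yl]-3a,4,5,7a-tetrahydro-1H-indene-4-carboxylic acid. Ring A = C3a–C4–C5–C6=C7–C7a, ring B = C1–C2=C3–C3a–C7a.
- Intermediates 6–13 are numbered as 2-benzofuran-1(3H)-ones: C3 = acetal carbon (future formyl carbon), C3a = future C5, C7a = future C4, C4 = future C6, C5 = future C7, C6 = future C7a, C7 = future C3a.
- "Menthyl" means (1S,2R,5S)-5-methyl-2-(propan-2-yl)cyclohexyl, from (+)-menthol.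
- Assumption: the (5S) epimer of acetal 4 can be collected by crystallisation with acid re-equilibration of the mother liquor, by analogy with the parent menthyloxyfuranone; otherwise the epimers are separated by chromatography.

Step 1
Reactants: 1 2,3-dimethylmaleic anhydride
Product: 2 rac-5-hydroxy-3,4-dimethylfuran-2(5H)-one
Conditions: LiAlH(OtBu)3 (1.1 equiv), THF, −30 to 0 °C; aq. HCl work-up
Reagents that add atoms: none
Why: Partial hydride reduction of a symmetric cyclic anhydride with a bulky alkoxyaluminium hydride should stop at the hydroxybutenolide (pseudo-acid), because the tetrahedral aluminate does not collapse at low temperature.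

Step 2
Reactants: 2 rac-5-hydroxy-3,4-dimethylfuran-2(5H)-one; 3 (+)-menthol
Product: 4 (5S)-3,4-dimethyl-5-(menthyloxy)furan-2(5H)-one
Conditions: TsOH·H2O (cat.), toluene, reflux, Dean–Stark trap; crystallisation from hexane
Reagents that add atoms: none
Why: Acid-catalysed acetalisation of the pseudo-acid; the C5 epimers interconvert through the oxocarbenium ion, so crystallisation with re-equilibration should funnel the material into the (5S) epimer, whose acetal carbon later fixes the absolute configuration.

Step 3
Reactants: 4 (5S)-3,4-dimethyl-5-(menthyloxy)furan-2(5H)-one; 5 (E)-3-(tert-butyldimethylsilyloxy)-N,N-dimethylbuta-1,3-dien-1-amine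
Product: 7 cis-fused enone lactone acetal, via aminosilyloxycyclohexene cycloadduct 6 (not isolated)
Conditions: toluene, 100 °C, sealed tube; then 1 M HCl, THF, 0 °C
Reagents that add atoms: none
Why: Normal-demand Diels–Alder reaction in which the nucleophilic CH2 terminus of the diene bonds to the β-carbon of the butenolide and the diene adds anti to the menthyloxy group, setting both quaternary centres cis (future C4 and C5); acid then hydrolyses the silyl enol ether and eliminates dimethylamine to give the enone.

Step 4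
Reactants: 7 cis-fused enone lactone acetal; 8 isopropenylmagnesium bromide
Product: 9 trimethylsilyl enol ether carrying the 7-isopropenyl group
Conditions: CH2=C(CH3)MgBr (2 equiv), CuBr·SMe2 (15 mol %), Me3SiCl (3 equiv), THF, −78 to −40 °C; Et3N, aq. NaHCO3
Reagents that add atoms: chlorotrimethylsilane, C[Si](C)(C)Cl
Why: Copper-catalysed, silyl-chloride-accelerated conjugate addition of a Grignard reagent with in situ O-silylation; the nucleophile is expected to add to the convex face of the cis-fused bicycle, anti to the lactone ring and its carbonyl on the neighbouring quaternary carbon, which places the isopropenyl group cis to the angular methyl groups (future C3a).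

Step 5
Reactants: 9 trimethylsilyl enol ether carrying the 7-isopropenyl group
Product: 10 trans-6-ethyl-7-isopropenyl ketone
Conditions: EtI (5 equiv), BnMe3N+ F− (1.2 equiv, dried), 4 Å molecular sieves, THF, 0 °C to rt
Reagents that add atoms: iodoethane, CCI
Why: Fluoride-induced regiospecific alkylation of a silyl enol ether; the ammonium enolate should be ethylated anti to the adjacent isopropenyl group, giving the trans diequatorial ketone (future C7a), which is also the thermodynamically favoured epimer.

Step 6
Reactants: 10 trans-6-ethyl-7-isopropenyl ketone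
Product: 11 enol triflate (C4=C5)
Conditions: KN(SiMe3)2 (1.1 equiv), THF, −78 °C; PhNTf2 (1.2 equiv), −78 to 0 °C; aq. NH4Cl
Reagents that add atoms: N-phenylbis(trifluoromethanesulfonimide), O=S(=O)(N(c1ccccc1)S(=O)(=O)C(F)(F)F)C(F)(F)F
Why: Kinetic enolisation and O-triflation; the base should remove a proton from the CH2 and not from the ethyl-bearing methine, so the enol triflate forms on the side that becomes C6=C7.

Step 7
Reactants: 11 enol triflate (C4=C5)
Product: 12 7-acetyl enol triflate
Conditions: O3, CH2Cl2, −78 °C (Sudan Red 7B end point); Me2S, −78 °C to rt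
Reagents that add atoms: ozone, [O-][O+]=O
Why: Ozonolysis is selective for the electron-rich 1,1-disubstituted olefin over the electron-poor enol triflate and unveils the acetyl group, whose α-stereocentre stays in the favoured trans equatorial arrangement.

Step 8
Reactants: 12 7-acetyl enol triflate
Product: 13 7-acetyl-6-ethyl-5-methyl cyclohexene lactone acetal
Conditions: MeZnCl (2.5 equiv), Pd(PPh3)4 (5 mol %), THF, 50 °C
Reagents that add atoms: methylzinc chloride, C[Zn]Cl
Why: Negishi cross-coupling of the enol triflate; the organozinc reagent tolerates the methyl ketone and the lactone, and it installs the C7 methyl group on the C6=C7 olefin without touching a stereocentre.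

Step 9
Reactants: 13 7-acetyl-6-ethyl-5-methyl cyclohexene lactone acetal
Product: 16 tricyclic lactone acetal with ring B closed, via diazoalkene 14 (not isolated), via alkylidene carbene 15 (not isolated)
Conditions: Me3SiCHN2 (2.0 equiv), n-BuLi (1.9 equiv), THF, −78 °C; then 13, −78 °C to rt
Reagents that add atoms: (trimethylsilyl)diazomethane, C[Si](C)(C)C=[N+]=[N-]
Why: Lithiated Me3SiCHN2 adds to the methyl ketone, Peterson-type loss of Me3SiOLi gives diazoalkene 14, N2 is lost, and singlet alkylidene carbene 15 inserts concertedly and with retention into a C–H bond five atoms away; the closest known reaction type is cyclopentene synthesis by alkylidene carbene 1,5 C–H insertion under Colvin conditions. Ring B is closed in the 1,5-insertion mode: the carbene carbon becomes C2 and bonds to the ethyl CH2, which becomes C1, while C3 keeps its methyl group, so the 1-methylcyclopentene pattern arises directly. The new stereocentre C1 is set by the choice between the two diastereotopic methylene hydrogens: with the carbene arm and the ethyl group trans-diequatorial, the transition state that keeps the terminal CH3 away from C7 and its methyl group (CH3 cis to H-7a) should be favoured and gives the required (1R) arrangement. The trans ring fusion C3a/C7a was set in steps 4 and 5 and is not touched. The step needs site selectivity for this secondary C–H bond over the primary C–H bonds of the 4-methyl group, over [2+1] addition to C6=C7 and over 1,2-shift to an alkyne; the intrinsic secondary-over-primary preference of alkylidene carbenes, the anti-periplanar and so out-of-reach position of C7 relative to the carbene arm, and the poor migratory aptitude of alkyl groups should secure these.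

Step 10
Reactants: 16 tricyclic lactone acetal with ring B closed
Product: 17 5-formyl acid (in equilibrium with its cyclic hydroxylactone)
Conditions: LiOH (5 equiv), THF–H2O (3:1), 50 °C; then 1 M HCl to pH 3, 0 °C
Reagents that add atoms: lithium hydroxide, [Li+].[OH-]
Why: Saponification of the pseudo-ester: hydroxide opens the lactone, the released hemiacetal collapses to the non-enolisable C5 aldehyde and menthol, and no stereocentre can epimerise because C4 and C5 are quaternary.

Step 11
Reactants: 17 5-formyl acid; 18 2-(triphenyl-λ5-phosphanylidene)propanal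
Product: 19 (E)-enal acid
Conditions: 18 (3 equiv), toluene, 110 °C
Reagents that add atoms: none
Why: Wittig olefination with a formyl-stabilised ylide, which should trap the open aldehyde tautomer and give the (E)-2-methyl enal with the usual selectivity of stabilised ylides.

Step 12
Reactants: 19 (E)-enal acid; 20 diethyl benzylphosphonate
Product: 21 27-nor-zyggomphic acid B
Conditions: 20 (2.5 equiv), NaH (4 equiv), THF, 0 °C to rt; aq. HCl work-up
Reagents that add atoms: none
Why: Horner–Wadsworth–Emmons olefination of the enal with the benzylphosphonate anion, which is (E)-selective and completes the (1E,3E)-diene while the carboxylate formed in situ stays inert.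

Compound list
1 | 2,3-dimethylmaleic anhydride | CC1=C(C)C(=O)OC1=O | starting material
2 | rac-5-hydroxy-3,4-dimethylfuran-2(5H)-one | CC1=C(C)C(O)OC1=O | intermediate
3 | (+)-menthol, (1S,2R,5S)-5-methyl-2-(propan-2-yl)cyclohexan-1-ol | CC(C)[C@H]1CC[C@H](C)C[C@@H]1O | starting material
4 | (5S)-3,4-dimethyl-5-(menthyloxy)furan-2(5H)-one | CC1=C(C)[C@@H](O[C@H]2C[C@@H](C)CC[C@@H]2C(C)C)OC1=O | intermediate
5 | (E)-3-(tert-butyldimethylsilyloxy)-N,N-dimethylbuta-1,3-dien-1-amine | C=C(O[Si](C)(C)C(C)(C)C)/C=C/N(C)C | starting material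
6 | cycloadduct: cis-fused 7-(dimethylamino)-5-(tert-butyldimethylsilyloxy)-3-(menthyloxy)-3a,7a-dimethyl-3a,4,7,7a-tetrahydro-2-benzofuran-1(3H)-one (C7 epimers) | CN(C)C1C=C(O[Si](C)(C)C(C)(C)C)C[C@]2(C)[C@@H](O[C@H]3C[C@@H](C)CC[C@@H]3C(C)C)OC(=O)[C@]12C | intermediate
7 | cis-fused enone lactone acetal: 3-(menthyloxy)-3a,7a-dimethyl-3a,4-dihydro-2-benzofuran-1,5(3H,7aH)-dione, menthyloxy cis to both angular methyls | O=C1C[C@]2(C)[C@@H](O[C@H]3C[C@@H](C)CC[C@@H]3C(C)C)OC(=O)[C@]2(C)C=C1 | intermediate
8 | isopropenylmagnesium bromide, CH2=C(CH3)MgBr | C=C(C)[Mg]Br | starting material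
9 | 3-(menthyloxy)-3a,7a-dimethyl-7-(prop-1-en-2-yl)-5-(trimethylsilyloxy)-3a,4,7,7a-tetrahydro-2-benzofuran-1(3H)-one, isopropenyl cis to the angular methyls | C[Si](C)(C)OC1=C[C@H](C(C)=C)[C@@]2(C)C(=O)O[C@H](O[C@H]3C[C@@H](C)CC[C@@H]3C(C)C)[C@@]2(C)C1 | intermediate
10 | 6-ethyl-3-(menthyloxy)-3a,7a-dimethyl-7-(prop-1-en-2-yl)hexahydro-2-benzofuran-1,5-dione, ethyl trans to isopropenyl | O=C1[C@@H](CC)[C@H](C(C)=C)[C@@]2(C)C(=O)O[C@H](O[C@H]3C[C@@H](C)CC[C@@H]3C(C)C)[C@@]2(C)C1 | intermediate
11 | 6-ethyl-3-(menthyloxy)-3a,7a-dimethyl-1-oxo-7-(prop-1-en-2-yl)-1,3,3a,6,7,7a-hexahydro-2-benzofuran-5-yl trifluoromethanesulfonate | FC(F)(F)S(=O)(=O)OC1=C[C@]2(C)[C@@H](O[C@H]3C[C@@H](C)CC[C@@H]3C(C)C)OC(=O)[C@]2(C)[C@@H](C(C)=C)[C@@H]1CC | intermediate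
12 | 7-acetyl-6-ethyl-3-(menthyloxy)-3a,7a-dimethyl-1-oxo-1,3,3a,6,7,7a-hexahydro-2-benzofuran-5-yl trifluoromethanesulfonate | FC(F)(F)S(=O)(=O)OC1=C[C@]2(C)[C@@H](O[C@H]3C[C@@H](C)CC[C@@H]3C(C)C)OC(=O)[C@]2(C)[C@@H](C(C)=O)[C@@H]1CC | intermediate
13 | 7-acetyl-6-ethyl-3-(menthyloxy)-3a,5,7a-trimethyl-3a,6,7,7a-tetrahydro-2-benzofuran-1(3H)-one, acetyl trans to ethyl | CC1=C[C@]2(C)[C@@H](O[C@H]3C[C@@H](C)CC[C@@H]3C(C)C)OC(=O)[C@]2(C)[C@@H](C(C)=O)[C@@H]1CC | intermediate
14 | diazoalkene: 7-(1-diazoprop-1-en-2-yl) analogue of 13 | CC1=C[C@]2(C)[C@@H](O[C@H]3C[C@@H](C)CC[C@@H]3C(C)C)OC(=O)[C@]2(C)[C@@H](C(C)=C=[N+]=[N-])[C@@H]1CC | intermediate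
15 | alkylidene carbene: 7-(1-methylvinylidene) analogue of 13 | CC1=C[C@]2(C)[C@@H](O[C@H]3C[C@@H](C)CC[C@@H]3C(C)C)OC(=O)[C@]2(C)[C@@H](C(C)=[C])[C@@H]1CC | intermediate
16 | tricyclic lactone acetal: the 1,3,4,5,7-pentamethyl-3a,4,5,7a-tetrahydro-1H-indene core of the target with the C4 carboxyl and the C5 formyl carbon tied as a cis-fused γ-lactone menthyl acetal; configuration at C1, C3a, C4, C5, C7a as in the target | CC1=C[C@]2(C)[C@@H](O[C@H]4C[C@@H](C)CC[C@@H]4C(C)C)OC(=O)[C@]2(C)[C@H]3C(C)=C[C@@H](C)[C@H]13 | intermediate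
17 | 5-formyl-1,3,4,5,7-pentamethyl-3a,4,5,7a-tetrahydro-1H-indene-4-carboxylic acid, configuration as in the target (ring-chain tautomer: hydroxylactone) | CC1=C[C@](C)(C=O)[C@](C)(C(=O)O)[C@H]2C(C)=C[C@@H](C)[C@H]12 | intermediate
18 | 2-(triphenyl-λ5-phosphanylidene)propanal | CC(C=O)=P(c1ccccc1)(c1ccccc1)c1ccccc1 | starting material
19 | 1,3,4,5,7-pentamethyl-5-[(1E)-2-methyl-3-oxoprop-1-en-1-yl]-3a,4,5,7a-tetrahydro-1H-indene-4-carboxylic acid, configuration as in the target | CC1=C[C@](C)(/C=C(C)/C=O)[C@](C)(C(=O)O)[C@H]2C(C)=C[C@@H](C)[C@H]12 | intermediate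
20 | diethyl benzylphosphonate | CCOP(=O)(Cc1ccccc1)OCC | starting material
21 | 27-nor-zyggomphic acid B, (1R,3aR,4R,5S,7aS)-1,3,4,5,7-pentamethyl-5-[(1E,3E)-2-methyl-4-phenylbuta-1,3-dien-1-yl]-3a,4,5,7a-tetrahydro-1H-indene-4-carboxylic acid | CC1=C[C@](C)(/C=C(C)/C=C/c2ccccc2)[C@](C)(C(=O)O)[C@H]2C(C)=C[C@@H](C)[C@H]12 | target

Total step count: 12
Longest linear sequence: 12 steps (1 to 21)

Steps most likely to fail

Step 9. The lithiated diazomethane may merely enolise the hindered methyl ketone, or the insertion may discriminate poorly between the two methylene hydrogens. The fallback closes ring B by ring-closing metathesis at C2=C3; it sets out from 9 and comes back to the route at 16. Commercial (E)-pent-3-en-2-ol is converted with ClCO2Me and pyridine into racemic (E)-pent-3-en-2-yl methyl carbonate F1. Palladium-catalysed asymmetric allylic alkylation of 9 with it uses Pd2(dba)3, the N,N'-(cyclohexane-1,2-diyl)bis[2-(diphenylphosphino)benzamide] ligand and Bu4N+ Ph3SiF2− in THF; the ligand antipode is chosen to set the required configuration at the new methine. The reaction runs through the symmetrical 1,3-dimethylallyl complex, so regiochemistry is no issue, and should give the trans 6-[(E)-pent-3-en-2-yl] ketone F2. KN(SiMe3)2 and PhNTf2 then give the enol triflate F3, and MeZnCl with Pd(PPh3)4 gives the triene F4. Second-generation Grubbs catalyst, RuCl2(=CHPh)(H2IMes)(PCy3), in toluene at 80 °C closes ring B with loss of propene and gives 16.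

Step 3. The tetrasubstituted, singly activated dienophile may react more slowly than the aminosilyloxydiene decomposes. The fallback runs the cycloaddition on the doubly activated anhydride; it sets out from 1 (with 5) and comes back at 7. The Diels–Alder reaction gives the racemic anhydride cycloadduct F5. LiAlH(OtBu)3 at −40 °C should reduce the less hindered carbonyl, the one on the carbon next to the ring CH2, and 1 M HCl then unveils the enone to give the racemic hydroxylactone enone F6. Acetalisation with (+)-menthol 3 (TsOH, toluene) gives 7 and the diastereomeric acetal F7, which are separated by crystallisation or chromatography.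

Step 11. The olefination may stall because the aldehyde is neopentylic, flanked by two quaternary carbons, and largely masked as its hydroxylactone tautomer. The fallback uses a smaller, more nucleophilic phosphonate carbanion and adjusts the oxidation level afterwards; it sets out from 17 and comes back at 19. Horner–Wadsworth–Emmons reaction with triethyl 2-phosphonopropionate and NaH in THF at reflux gives the (E)-enoate acid F8, i-Bu2AlH at −78 °C gives the allylic alcohol acid F9, and MnO2 in CH2Cl2 gives 19.

Further compounds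
F1 | step 9 | rac-(E)-pent-3-en-2-yl methyl carbonate | COC(=O)OC(C)/C=C/C
F2 | step 9 | 3-(menthyloxy)-3a,7a-dimethyl-6-[(E)-pent-3-en-2-yl]-7-(prop-1-en-2-yl)hexahydro-2-benzofuran-1,5-dione | O=C1[C@@H]([C@H](C)/C=C/C)[C@H](C(C)=C)[C@@]2(C)C(=O)O[C@H](O[C@H]3C[C@@H](C)CC[C@@H]3C(C)C)[C@@]2(C)C1
F3 | step 9 | enol triflate of F2 (C4=C5) | FC(F)(F)S(=O)(=O)OC1=C[C@]2(C)[C@@H](O[C@H]3C[C@@H](C)CC[C@@H]3C(C)C)OC(=O)[C@]2(C)[C@@H](C(C)=C)[C@@H]1[C@H](C)/C=C/C
F4 | step 9 | 3-(menthyloxy)-3a,5,7a-trimethyl-6-[(E)-pent-3-en-2-yl]-7-(prop-1-en-2-yl)-3a,6,7,7a-tetrahydro-2-benzofuran-1(3H)-one | CC1=C[C@]2(C)[C@@H](O[C@H]3C[C@@H](C)CC[C@@H]3C(C)C)OC(=O)[C@]2(C)[C@@H](C(C)=C)[C@@H]1[C@H](C)/C=C/C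
F5 | step 3 | racemic cis-fused anhydride cycloadduct of 1 and 5 (one enantiomer drawn) | CN(C)C1C=C(O[Si](C)(C)C(C)(C)C)C[C@]2(C)C(=O)OC(=O)[C@]12C
F6 | step 3 | racemic 3-hydroxy-3a,7a-dimethyl-3a,4-dihydro-2-benzofuran-1,5(3H,7aH)-dione (one enantiomer drawn) | O=C1C[C@]2(C)C(O)OC(=O)[C@]2(C)C=C1
F7 | step 3 | diastereomer of 7 with the enantiomeric bicyclic core | O=C1C[C@@]2(C)[C@H](O[C@H]3C[C@@H](C)CC[C@@H]3C(C)C)OC(=O)[C@@]2(C)C=C1
F8 | step 11 | 5-[(1E)-3-ethoxy-2-methyl-3-oxoprop-1-en-1-yl]-1,3,4,5,7-pentamethyl-3a,4,5,7a-tetrahydro-1H-indene-4-carboxylic acid | CC1=C[C@](C)(/C=C(C)/C(=O)OCC)[C@](C)(C(=O)O)[C@H]2C(C)=C[C@@H](C)[C@H]12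
F9 | step 11 | 5-[(1E)-3-hydroxy-2-methylprop-1-en-1-yl]-1,3,4,5,7-pentamethyl-3a,4,5,7a-tetrahydro-1H-indene-4-carboxylic acid | CC1=C[C@](C)(/C=C(C)/CO)[C@](C)(C(=O)O)[C@H]2C(C)=C[C@@H](C)[C@H]12
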